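On the central benzene ring, C1 carries the methide carbon bound to a 4-oxygenated phenyl ring. The neighbouring C6 carries a two-carbon alkyne ending in an identical ring. Both arms are therefore traced to one symmetrical 1,3-diaryl-1,3-diketone. Its acyl–CH2 bond is opened across the C1–C6 triple bond of an aryne, forming C6–CH2 and C1–C(=O) in a single operation. The aryne precursor is an ortho-silylaryl triflate flanked by chlorine at C2 (regiocontrol, later Suzuki handle) and a protected hydroxymethyl group at C5. Every hydroxyl travels as a MOM ether, so one mild acid treatment completes the synthesis.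

Key step: step 9

Atom labels: central benzene C1 (methide carbon), C2 (2,4-dihydroxyphenyl ring), C3 and C4 (H), C5 (CH2OH), C6 (alkyne).

Assumption: the open p-quinone methide as drawn is the form in which the deprotected compound is isolated. Addition of the 2'-hydroxyl to the methide carbon is taken to be reversible and disfavoured.

Remarks on the design:
- (a) Methyl ethers would be the cheapest phenol protection. Their removal needs a boron trihalide, which would also turn the C5 benzylic C–O bond into a C–halogen bond. Acetal protection throughout costs five routine steps outside the longest sequence and makes the last step a mild solvolysis.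
- (b) The ester is kept until after silylation and is then reduced together with the carbamate. A benzylic alkoxide next to an aryl carbamate invites O-to-O carbamoyl transfer, which is harmless only if the carbamate is being removed anyway. This ordering also saves one step.
- (c) 1-Bromo-4-(methoxymethoxy)benzene is taken to be a catalogue compound.

Step 1
Reactants: 1 methyl 4-chloro-2-hydroxybenzoate
Product: 2 methyl 4-chloro-2-[(diethylcarbamoyl)oxy]benzoate
Conditions: Et2NCOCl, K2CO3, MeCN, reflux
Reagents that add atoms: N,N-diethylcarbamoyl chloride, CCN(CC)C(=O)Cl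
Why: O-carbamoylation of the phenoxide is routine and installs a strong oxygen-based directing group for ortho-metalation without touching the ester or the chloride.

Step 2
Reactants: 2 methyl 4-chloro-2-[(diethylcarbamoyl)oxy]benzoate
Product: 4 methyl 4-chloro-2-[(diethylcarbamoyl)oxy]-3-(trimethylsilyl)benzoate, via C3-lithiated carbamate 3 (not isolated)
Conditions: Me3SiCl (3 equiv) present from the start, LiN(i-Pr)2 (1.2 equiv) added dropwise, THF, −78 °C
Reagents that add atoms: chlorotrimethylsilane, C[Si](C)(C)Cl
Why: Directed ortho-metalation with in situ quench, in which the only C–H flanked by two acidifying groups (O-carbamate and chlorine) is removed and the aryllithium is silylated as it forms, before it can attack the ester, undergo anionic Fries migration or lose LiCl.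

Step 3
Reactants: 4 methyl 4-chloro-2-[(diethylcarbamoyl)oxy]-3-(trimethylsilyl)benzoate
Product: 5 3-chloro-6-(hydroxymethyl)-2-(trimethylsilyl)phenol
Conditions: LiAlH4, THF, 0 °C → reflux; aq. KNaC4H4O6 work-up (no mineral acid)
Reagents that add atoms: none
Why: Hydride reduction takes the ester to the primary alcohol and reductively cleaves the aryl carbamate in the same flask, so any carbamoyl shift to the benzylic alkoxide is inconsequential because the shifted carbamate is reduced as well, while aryl chloride and aryl silane are inert.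

Step 4
Reactants: 5 3-chloro-6-(hydroxymethyl)-2-(trimethylsilyl)phenol
Product: 6 3-chloro-6-(hydroxymethyl)-2-(trimethylsilyl)phenyl trifluoromethanesulfonate
Conditions: PhNTf2, Et3N, DMAP (cat.), CH2Cl2, rt
Reagents that add atoms: N-phenylbis(trifluoromethanesulfonimide), O=S(=O)(N(c1ccccc1)S(=O)(=O)C(F)(F)F)C(F)(F)F
Why: Chemoselective O-sulfonylation, since this mild triflyl donor reacts only with the amine-generated phenoxide and leaves a neutral primary alcohol alone.

Step 5
Reactants: 6 3-chloro-6-(hydroxymethyl)-2-(trimethylsilyl)phenyl trifluoromethanesulfonate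
Product: 7 3-chloro-6-[(methoxymethoxy)methyl]-2-(trimethylsilyl)phenyl trifluoromethanesulfonate
Conditions: MOMCl, i-Pr2NEt, CH2Cl2, 0 °C → rt
Reagents that add atoms: chloromethyl methyl ether, COCCl
Why: Standard acetal protection of a primary alcohol under amine base, free of fluoride or hard oxygen bases so the silyl/triflate pair survives, giving an ether inert to fluoride, amide bases, aqueous phosphate and aryllithiums.

Step 6
Reactants: 8 4'-hydroxyacetophenone
Product: 9 4'-(methoxymethoxy)acetophenone
Conditions: MOMCl, i-Pr2NEt, CH2Cl2, 0 °C → rt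
Reagents that add atoms: chloromethyl methyl ether, COCCl
Why: Routine O-alkylation of an acidic phenol to its MOM ether.

Step 7
Reactants: 10 methyl 4-hydroxybenzoate
Product: 11 methyl 4-(methoxymethoxy)benzoate
Conditions: MOMCl, i-Pr2NEt, CH2Cl2, 0 °C → rt
Reagents that add atoms: chloromethyl methyl ether, COCCl
Why: Routine O-alkylation of an acidic phenol to its MOM ether.

Step 8
Reactants: 9 4'-(methoxymethoxy)acetophenone; 11 methyl 4-(methoxymethoxy)benzoate
Product: 12 1,3-bis[4-(methoxymethoxy)phenyl]propane-1,3-dione
Conditions: NaH (2.2 equiv), THF, reflux; AcOH quench, 0 °C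
Reagents that add atoms: none
Why: Crossed Claisen condensation of a methyl ketone enolate with a non-enolisable benzoate, driven to completion by irreversible deprotonation of the 1,3-diketone formed.

Step 9
Reactants: 7 3-chloro-6-[(methoxymethoxy)methyl]-2-(trimethylsilyl)phenyl trifluoromethanesulfonate; 12 1,3-bis[4-(methoxymethoxy)phenyl]propane-1,3-dione
Product: 15 2-{3-chloro-6-[(methoxymethoxy)methyl]-2-[4-(methoxymethoxy)benzoyl]phenyl}-1-[4-(methoxymethoxy)phenyl]ethan-1-one, via aryne 13 (not isolated), via benzocyclobutenoxide 14 (not isolated)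
Conditions: CsF (3 equiv), 12 (1.5 equiv), MeCN, 80 °C, slow addition of 7
Reagents that add atoms: none
Why: Fluoride attacks silicon of 7 and triflate (a far better leaving group than the chloride on the other flank) departs to release aryne 13; the caesium enolate of 12 adds through carbon to C6, the aryl anion at C1 adds to the nearby carbonyl (4-exo-trig) to give 14, and retro-aldol-type opening of the strained ring moves the aroyl group to C1, the resulting benzylic enolate being protonated by further 12. This is the aryne acyl-alkylation known for β-ketoesters, malonates and 1,3-diketones. No ring persists in 15, the four-membered ring of 14 being transient, and 15 has no stereocentre, so the configuration of 14 is irrelevant. The selectivity needed is regiochemical: the σ-withdrawing chlorine at C2 distorts the aryne so that C6 is the more linear, electrophilic terminus and charge builds up at C1 next to chlorine, whereas the CH2OMOM group at C5 polarises little and is about as large as chlorine, so steric effects roughly cancel. Because 12 is symmetrical either acyl–CH2 bond gives the same product, and excess 12 together with slow addition of 7 suppresses a second arylation of 15. MOM ethers, the only protecting groups present, are inert to fluoride.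

Step 10
Reactants: 15 2-{3-chloro-6-[(methoxymethoxy)methyl]-2-[4-(methoxymethoxy)benzoyl]phenyl}-1-[4-(methoxymethoxy)phenyl]ethan-1-one
Product: 17 {6-chloro-3-[(methoxymethoxy)methyl]-2-{[4-(methoxymethoxy)phenyl]ethynyl}phenyl}[4-(methoxymethoxy)phenyl]methanone, via (Z)-enol triflate 16 (not isolated)
Conditions: KN(SiMe3)2 (1.1 equiv), THF, −78 °C; PhNTf2 (1.15 equiv), −78 → 0 °C; KN(SiMe3)2 (1.5 equiv), −78 °C → rt
Reagents that add atoms: none
Why: Ketone-to-alkyne dehydration by enolate O-triflation and anti E2 elimination, in which only the deoxybenzoin ketone can enolise, its (Z)-enolate (aryl groups trans) places the vinylic hydrogen anti to the triflate, and the second charge of base expels triflate.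

Step 11
Reactants: 18 4-bromobenzene-1,3-diol
Product: 19 1-bromo-2,4-bis(methoxymethoxy)benzene
Conditions: MOMCl (2.5 equiv), i-Pr2NEt, CH2Cl2, 0 °C → rt
Reagents that add atoms: chloromethyl methyl ether, COCCl
Why: Routine double O-alkylation of a resorcinol to its bis-MOM ether.

Step 12
Reactants: 19 1-bromo-2,4-bis(methoxymethoxy)benzene
Product: 21 2-[2,4-bis(methoxymethoxy)phenyl]-4,4,5,5-tetramethyl-1,3,2-dioxaborolane, via aryllithium 20 (not isolated)
Conditions: n-BuLi, THF, −78 °C; i-PrOBpin, −78 °C → rt; H2O
Reagents that add atoms: 2-isopropoxy-4,4,5,5-tetramethyl-1,3,2-dioxaborolane, CC(C)OB1OC(C)(C)C(C)(C)O1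
Why: Bromine–lithium exchange followed by borylation gives the pinacol boronate after a neutral work-up that spares the acetals, and the ester resists protodeboronation better than the free electron-rich boronic acid.

Step 13
Reactants: 17 {6-chloro-3-[(methoxymethoxy)methyl]-2-{[4-(methoxymethoxy)phenyl]ethynyl}phenyl}[4-(methoxymethoxy)phenyl]methanone; 21 2-[2,4-bis(methoxymethoxy)phenyl]-4,4,5,5-tetramethyl-1,3,2-dioxaborolane
Product: 22 {2',4'-bis(methoxymethoxy)-4-[(methoxymethoxy)methyl]-3-{[4-(methoxymethoxy)phenyl]ethynyl}biphenyl-2-yl}[4-(methoxymethoxy)phenyl]methanone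
Conditions: Pd(OAc)2 (5 mol %), SPhos (10 mol %), K3PO4, toluene–H2O, 95 °C
Reagents that add atoms: none
Why: Suzuki–Miyaura coupling in which the C2–Cl bond is activated for oxidative addition by the ortho aroyl group, the bulky electron-rich biaryl phosphine copes with aryl chlorides and ortho-substituted partners, and alkyne, ketone and MOM ethers are spectators.

Step 14
Reactants: 23 1-bromo-4-(methoxymethoxy)benzene; 22 {2',4'-bis(methoxymethoxy)-4-[(methoxymethoxy)methyl]-3-{[4-(methoxymethoxy)phenyl]ethynyl}biphenyl-2-yl}[4-(methoxymethoxy)phenyl]methanone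
Product: 25 {2',4'-bis(methoxymethoxy)-4-[(methoxymethoxy)methyl]-3-{[4-(methoxymethoxy)phenyl]ethynyl}biphenyl-2-yl}bis[4-(methoxymethoxy)phenyl]methanol, via 4-(methoxymethoxy)phenyllithium 24 (not isolated)
Conditions: 23 (3.2 equiv), n-BuLi (3 equiv), THF, −78 °C; then 22, −78 → −20 °C; H2O quench at −40 °C
Reagents that add atoms: none
Why: 1,2-Addition of an aryllithium to a non-enolisable diaryl ketone leaves addition as the only productive pathway despite two ortho substituents, a cold quench keeps the tertiary alkoxide away from the neighbouring alkyne, and the new carbinol carbon bears two identical aryl groups and is not stereogenic.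

Step 15
Reactants: 25 {2',4'-bis(methoxymethoxy)-4-[(methoxymethoxy)methyl]-3-{[4-(methoxymethoxy)phenyl]ethynyl}biphenyl-2-yl}bis[4-(methoxymethoxy)phenyl]methanol
Product: 27 selaginellin F, via deprotected carbinol 26 (not isolated)
Conditions: HCl (catalytic, from conc. aq. acid), MeOH–THF, 55 °C; neutral aqueous work-up
Reagents that add atoms: none
Why: Acid-catalysed acetal exchange with methanol removes all six MOM groups as dimethoxymethane, and the bis(4-hydroxyphenyl)carbinol then ionises and loses water, the classical dehydration of a 4-hydroxytriarylcarbinol to a fuchsone-type p-quinone methide, while the unactivated primary benzylic alcohol at C5 is not ionised.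

Compound list
1 | methyl 4-chloro-2-hydroxybenzoate | COC(=O)c1ccc(Cl)cc1O | starting material
2 | methyl 4-chloro-2-[(diethylcarbamoyl)oxy]benzoate | CCN(CC)C(=O)Oc1cc(Cl)ccc1C(=O)OC | intermediate
3 | methyl 4-chloro-2-[(diethylcarbamoyl)oxy]-3-lithiobenzoate (not isolated) | CCN(CC)C(=O)Oc1c([Li])c(Cl)ccc1C(=O)OC | intermediate
4 | methyl 4-chloro-2-[(diethylcarbamoyl)oxy]-3-(trimethylsilyl)benzoate | CCN(CC)C(=O)Oc1c([Si](C)(C)C)c(Cl)ccc1C(=O)OC | intermediate
5 | 3-chloro-6-(hydroxymethyl)-2-(trimethylsilyl)phenol | OCc1ccc(Cl)c([Si](C)(C)C)c1O | intermediate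
6 | 3-chloro-6-(hydroxymethyl)-2-(trimethylsilyl)phenyl trifluoromethanesulfonate | OCc1ccc(Cl)c([Si](C)(C)C)c1OS(=O)(=O)C(F)(F)F | intermediate
7 | 3-chloro-6-[(methoxymethoxy)methyl]-2-(trimethylsilyl)phenyl trifluoromethanesulfonate | COCOCc1ccc(Cl)c([Si](C)(C)C)c1OS(=O)(=O)C(F)(F)F | intermediate
8 | 4'-hydroxyacetophenone | CC(=O)c1ccc(O)cc1 | starting material
9 | 4'-(methoxymethoxy)acetophenone | COCOc1ccc(cc1)C(C)=O | intermediate
10 | methyl 4-hydroxybenzoate | COC(=O)c1ccc(O)cc1 | starting material
11 | methyl 4-(methoxymethoxy)benzoate | COCOc1ccc(cc1)C(=O)OC | intermediate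
12 | 1,3-bis[4-(methoxymethoxy)phenyl]propane-1,3-dione | COCOc1ccc(cc1)C(=O)CC(=O)c1ccc(OCOC)cc1 | intermediate
13 | 3-chloro-6-[(methoxymethoxy)methyl]benzyne (not isolated) | COCOCC1=CC=C(Cl)C#C1 | intermediate
14 | caesium benzocyclobutenoxide from C6–C and C1–C(O) bond formation (not isolated; configuration irrelevant) | COCOCc1ccc(Cl)c2c1C(C(=O)c1ccc(OCOC)cc1)C2([O-])c1ccc(OCOC)cc1.[Cs+] | intermediate
15 | 2-{3-chloro-6-[(methoxymethoxy)methyl]-2-[4-(methoxymethoxy)benzoyl]phenyl}-1-[4-(methoxymethoxy)phenyl]ethan-1-one | COCOCc1ccc(Cl)c(C(=O)c2ccc(OCOC)cc2)c1CC(=O)c1ccc(OCOC)cc1 | intermediate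
16 | (Z)-enol triflate of the deoxybenzoin ketone of 15 (not isolated) | COCOCc1ccc(Cl)c(C(=O)c2ccc(OCOC)cc2)c1/C=C(\OS(=O)(=O)C(F)(F)F)c1ccc(OCOC)cc1 | intermediate
17 | {6-chloro-3-[(methoxymethoxy)methyl]-2-{[4-(methoxymethoxy)phenyl]ethynyl}phenyl}[4-(methoxymethoxy)phenyl]methanone | COCOCc1ccc(Cl)c(C(=O)c2ccc(OCOC)cc2)c1C#Cc1ccc(OCOC)cc1 | intermediate
18 | 4-bromobenzene-1,3-diol | Oc1ccc(Br)c(O)c1 | starting material
19 | 1-bromo-2,4-bis(methoxymethoxy)benzene | COCOc1ccc(Br)c(OCOC)c1 | intermediate
20 | 2,4-bis(methoxymethoxy)phenyllithium (not isolated) | [Li]c1ccc(OCOC)cc1OCOC | intermediate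
21 | 2-[2,4-bis(methoxymethoxy)phenyl]-4,4,5,5-tetramethyl-1,3,2-dioxaborolane | COCOc1ccc(B2OC(C)(C)C(C)(C)O2)c(OCOC)c1 | intermediate
22 | {2',4'-bis(methoxymethoxy)-4-[(methoxymethoxy)methyl]-3-{[4-(methoxymethoxy)phenyl]ethynyl}biphenyl-2-yl}[4-(methoxymethoxy)phenyl]methanone | COCOCc1ccc(-c2ccc(OCOC)cc2OCOC)c(C(=O)c2ccc(OCOC)cc2)c1C#Cc1ccc(OCOC)cc1 | intermediate
23 | 1-bromo-4-(methoxymethoxy)benzene | COCOc1ccc(Br)cc1 | starting material
24 | 4-(methoxymethoxy)phenyllithium (not isolated) | [Li]c1ccc(OCOC)cc1 | intermediate
25 | {2',4'-bis(methoxymethoxy)-4-[(methoxymethoxy)methyl]-3-{[4-(methoxymethoxy)phenyl]ethynyl}biphenyl-2-yl}bis[4-(methoxymethoxy)phenyl]methanol | COCOCc1ccc(-c2ccc(OCOC)cc2OCOC)c(C(O)(c2ccc(OCOC)cc2)c2ccc(OCOC)cc2)c1C#Cc1ccc(OCOC)cc1 | intermediate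
26 | {2',4'-dihydroxy-4-(hydroxymethyl)-3-[(4-hydroxyphenyl)ethynyl]biphenyl-2-yl}bis(4-hydroxyphenyl)methanol (not isolated) | OCc1ccc(-c2ccc(O)cc2O)c(C(O)(c2ccc(O)cc2)c2ccc(O)cc2)c1C#Cc1ccc(O)cc1 | intermediate
27 | selaginellin F, 4-{[2',4'-dihydroxy-4-(hydroxymethyl)-3-[(4-hydroxyphenyl)ethynyl]biphenyl-2-yl](4-hydroxyphenyl)methylidene}cyclohexa-2,5-dien-1-one | O=C1C=CC(=C(c2ccc(O)cc2)c2c(-c3ccc(O)cc3O)ccc(CO)c2C#Cc2ccc(O)cc2)C=C1 | target

Total step count: 15.
Longest linear sequence: 10 steps (1–5, 9, 10, 13, 14, 15). Steps 6–8 and 11–12 are short side branches.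

Steps most likely to fail

**Step 9.**
- What may go wrong:
  - Regiocontrol could erode if the weakly withdrawing, cation-binding side chain at C5 offsets the bias set by chlorine.
  - The C1 aryl anion could be protonated too early, which stops the sequence at simple α-arylation.
  - The enol form could be O-arylated, or the product arylated a second time.
- Fallback: an aryne-free assembly by chemoselective couplings. It sets out from 7 and rejoins at 17, bypassing steps 9 and 10.
  - Ipso-iododesilylation of 7 with ICl (CH2Cl2, 0 °C → rt) should give 3-chloro-2-iodo-6-[(methoxymethoxy)methyl]phenyl trifluoromethanesulfonate F1.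
  - The reactivity order C–I > C–OTf > C–Cl then allows a carbonylative Suzuki–Miyaura coupling at iodine. The partner is purchased 4-(methoxymethoxy)phenylboronic acid (CO 1 atm, PdCl2(IPr)(3-chloropyridine), Cs2CO3, chlorobenzene, 80 °C). This should give 3-chloro-6-[(methoxymethoxy)methyl]-2-[4-(methoxymethoxy)benzoyl]phenyl trifluoromethanesulfonate F2.
  - A Sonogashira coupling at the triflate with purchased 1-ethynyl-4-(methoxymethoxy)benzene (PdCl2(PPh3)2, CuI, Et3N, DMF, 70 °C) leaves the chloride untouched and should deliver 17.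

**Step 14.**
- What may go wrong:
  - Addition to a carbonyl shielded by an ortho aryl ring and an ortho alkyne could be sluggish.
  - On warming, the tertiary alkoxide could close onto the alkyne (5-exo-dig).
- Fallback: reverse the order of the two aryl introductions, so that the nucleophile meets the smaller chloro ketone. It sets out from 17 and rejoins at 25.
  - Aryllithium 24 (from 23) is added to 17 at −78 °C. This should give {6-chloro-3-[(methoxymethoxy)methyl]-2-{[4-(methoxymethoxy)phenyl]ethynyl}phenyl}bis[4-(methoxymethoxy)phenyl]methanol F3.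
  - The chloride of F3 has only one ortho neighbour. It is then coupled with 21 under the conditions of step 13 (Pd(OAc)2, SPhos, K3PO4, toluene–H2O, 90 °C) to give 25.

**Step 15.**
- What may go wrong:
  - The aliphatic acetal could be lost more slowly than the five aryl acetals, prolonging the exposure of the cation and the quinone methide to acid.
  - The electron-rich resorcinol ring could capture the released one-carbon electrophile.
  - Acid could promote solvent addition to the donor-substituted alkyne.
  - The 2'-oxygen could close onto the cationic carbon.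
- Fallback: separate the deprotection from quinone methide formation by a reduce, deprotect, reoxidise sequence. It sets out from 25 and rejoins at 27.
  - Brief ionic reduction (Et3SiH, CF3CO2H 2 equiv, CH2Cl2, −20 °C) ionises only the highly stabilised carbinol. It should give the MOM-protected triarylmethane F4.
  - F4 has no cationic centre and tolerates the acetal exchange (HCl, MeOH–THF, 55 °C) for as long as needed. This should give the colourless leuco hexaol F5.
  - Dehydrogenation of the bis(4-hydroxyphenyl)methane C–H with DDQ (1 equiv, dioxane, rt) is the classical oxidation of a 4-hydroxytriarylmethane to its fuchsone. It should then furnish 27 under neutral conditions.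

Further compounds
F1 | step 9 | 3-chloro-2-iodo-6-[(methoxymethoxy)methyl]phenyl trifluoromethanesulfonate | COCOCc1ccc(Cl)c(I)c1OS(=O)(=O)C(F)(F)F
F2 | step 9 | 3-chloro-6-[(methoxymethoxy)methyl]-2-[4-(methoxymethoxy)benzoyl]phenyl trifluoromethanesulfonate | COCOCc1ccc(Cl)c(C(=O)c2ccc(OCOC)cc2)c1OS(=O)(=O)C(F)(F)F
F3 | step 14 | {6-chloro-3-[(methoxymethoxy)methyl]-2-{[4-(methoxymethoxy)phenyl]ethynyl}phenyl}bis[4-(methoxymethoxy)phenyl]methanol | COCOCc1ccc(Cl)c(C(O)(c2ccc(OCOC)cc2)c2ccc(OCOC)cc2)c1C#Cc1ccc(OCOC)cc1
F4 | step 15 | 2-{bis[4-(methoxymethoxy)phenyl]methyl}-2',4'-bis(methoxymethoxy)-4-[(methoxymethoxy)methyl]-3-{[4-(methoxymethoxy)phenyl]ethynyl}biphenyl | COCOCc1ccc(-c2ccc(OCOC)cc2OCOC)c(C(c2ccc(OCOC)cc2)c2ccc(OCOC)cc2)c1C#Cc1ccc(OCOC)cc1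
F5 | step 15 | 2-[bis(4-hydroxyphenyl)methyl]-4-(hydroxymethyl)-3-[(4-hydroxyphenyl)ethynyl]biphenyl-2',4'-diol | OCc1ccc(-c2ccc(O)cc2O)c(C(c2ccc(O)cc2)c2ccc(O)cc2)c1C#Cc1ccc(O)cc1
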